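The spirocyclopentane is cut into a three-carbon unit (C13H2–C14H–C26HOH) and the exocyclic two-carbon unit C12H2=C11. The key step exploits the spiro carbon C11, which lies between C10 (the methyl carbinol) and C6 (the CH) of the cyclohexane and is therefore the 2-position of cyclohexane-1,3-dione: in one pot a nitronate Michael addition to 2-methylenecyclohexane-1,3-dione forms C12–C13 and an acid-triggered aldol of the dione carbon onto a masked aldehyde forms C11–C26. The precursor is a nitromethyl menthyloxy-butyrolactone that carries C14; lactone closure locks the cis C14/C26 relationship, and the two equal carbonyl groups are told apart only afterwards.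

Key step: step 3

Remark on atom labels: C11 = spiro carbon; C12, C13 = the two CH2 of the cyclopentane; C14 = its CH bearing the triene; C26 = its CHOH; C10 = C(OH)CH3 and C6 = CH(3-hydroxypropyl) flank C11 in the cyclohexane; C7 = ring carbon of the exocyclic enal (C2 carries CH3, C1 = CHO); C3–C5 = hydroxypropyl chain; C15 (exo-methylene C27) to C23 = side chain, C28 = its CH2OH; C16 is the lactone carbonyl until step 14. The target is (6R,10S,11S,14R,26S), 2Z,16E,18Z.
Assumption: (5R)-5-[(1R,2S,5R)-menthyloxy]furan-2(5H)-one is purchased (otherwise two steps from furfural and (−)-menthol).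

Step 1
Reactants: 1 cyclohexane-1,3-dione; 2 N,N-dimethylmethyleneiminium iodide
Product: 3 2-[(dimethylamino)methyl]-3-hydroxycyclohex-2-en-1-one
Conditions: Et3N, CH2Cl2, 0 °C to rt
Reagents that add atoms: none
Why: Mannich reaction of the dione enol with the preformed iminium salt gives the 2-aminomethyl dione, a storable source of 2-methylenecyclohexane-1,3-dione.

Step 2
Reactants: 4 (5R)-5-[(1R,2S,5R)-menthyloxy]furan-2(5H)-one; 5 nitromethane
Product: 6 (4S,5R)-5-[(1R,2S,5R)-menthyloxy]-4-(nitromethyl)dihydrofuran-2(3H)-one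
Conditions: DBU (0.1 equiv), MeNO2 (5 equiv), CH2Cl2, 0 °C to rt
Reagents that add atoms: none
Why: Base-catalysed Michael addition of nitromethane to the butenolide should occur anti to the menthyloxy group on the acetal carbon (C26), which sets C14 (trans adduct) in the absolute sense of the target.

Step 3
Reactants: 3 2-[(dimethylamino)methyl]-3-hydroxycyclohex-2-en-1-one; 6 nitromethyl menthyloxy lactone (1.2 equiv)
Product: 9 nitro spiro lactone dione (cis-fused γ-lactone O26–C16 on the cyclopentane C11–C12–C13(NO2)–C14–C26; C11 spiro to cyclohexane-1,3-dione; C14 and C26 as in the target; C13 epimers), via 2-methylenecyclohexane-1,3-dione 7 (not isolated), via nitro Michael adduct 8 (not isolated)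
Conditions: Et3N (0.5 equiv), MeCN, 60 °C, N2 sweep; then AcOH, 0 °C; then TFA–H2O (4:1), 40 °C
Reagents that add atoms: none
Why: Warming expels dimethylamine from 3 (E1cB) to release the Michael acceptor 7, whose exocyclic CH2 (C12) is attacked by the nitronate carbon (C13) of 6 to give 8; aqueous acid then ionises the menthyloxy lactone acetal (acyloxocarbenium ion or free aldehyde) and the enol carbon C11 of the dione adds to C26, an intramolecular aldol reaction, after which the γ-lactone persists or re-closes. The closest known reaction types are the Michael alkylation of nitroalkanes with enones released from Mannich bases and the acid-mediated aldol cyclopentannulation of a ketone that carries a masked 3-oxopropyl chain. The cyclopentane closes in a 5-(enolexo)-exo-trig mode. C26 is the only lasting new stereocentre and is fixed by C14, because only the cis-fused bicyclic lactone can form and the aldol is reversible in acid; C13 is epimeric but loses its nitro group in step 4, and C11 is not yet stereogenic since both carbonyl arms are equal. The step needs C- instead of O-attack by the dione enol, secured by the five- versus seven-membered ring size, and single alkylation of the nitronate, secured by the branching next to C13 and the small excess of 6.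

Step 4
Reactants: 9 nitro spiro lactone dione
Product: 10 spiro lactone dione (C13 = CH2; C14 and C26 as in the target)
Conditions: Bu3SnH (5 equiv), AIBN, PhMe, 110 °C
Reagents that add atoms: none
Why: Radical denitration: the stannyl radical adds to a nitro oxygen, the C13–N bond fragments and the secondary C13 radical takes hydrogen from Bu3SnH under neutral conditions that leave dione and lactone intact.

Step 5
Reactants: 10 spiro lactone dione
Product: 11 mono enol triflate (C6=C7, OTf on C6; remaining ketone C10 on the cyclopentane face of the C26 oxygen, so C11 is configured as in the target)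
Conditions: KN(SiMe3)2 (1.05 equiv), THF, −78 °C; then PhNTf2, −78 to 0 °C
Reagents that add atoms: N-phenylbis(trifluoromethanesulfonimide) O=S(=O)(N(c1ccccc1)S(=O)(=O)C(F)(F)F)C(F)(F)F
Why: Kinetic enolisation and O-triflation (enol triflate formation) should take place at the α-CH2 of the carbonyl remote from the lactone, because the cis-fused lactone lies over the other carbonyl and its α-hydrogens; this choice makes C11 a stereocentre of the required sense.

Step 6
Reactants: 11 mono enol triflate
Product: 12 tertiary alcohol (C10: CH3 cis to C12, OH cis to C26)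
Conditions: MeLi, CeCl3, THF, −78 °C
Reagents that add atoms: methyllithium [Li]C
Why: Organocerium 1,2-addition is non-enolising and selective for the ketone over lactone and enol triflate, and Felkin–Anh attack anti to the bulkier C26 branch of the quaternary C11 (on the side of the C12 methylene) should set C10.

Step 7
Reactants: 12 tertiary alcohol enol triflate; 13 allyloxy(tert-butyl)dimethylsilane
Product: 15 cyclohexene with the 3-(silyloxy)propyl chain on C6 (C6=C7), via B-alkyl-9-BBN 14 (not isolated)
Conditions: 13, 9-BBN dimer, THF, 0 °C to rt; then 12, Pd(dppf)Cl2 (5 mol%), AsPh3, Cs2CO3, DMF–H2O, rt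
Reagents that add atoms: none
Why: Anti-Markovnikov hydroboration of 13 and B-alkyl Suzuki–Miyaura coupling with the enol triflate attach C5–C3 to C6.

Step 8
Reactants: 15 trisubstituted cyclohexene
Product: 16 C7 alcohol (6-H cis to C12, chain cis to C26; 7-OH cis to 6-H)
Conditions: BH3·THF (3 equiv), THF, 0 °C to rt; then aq. NaOH, H2O2, 0 °C; then dilute HCl (lactone re-closure)
Reagents that add atoms: hydrogen peroxide OO
Why: Hydroboration–oxidation puts boron on the less substituted C7 and hydrogen syn on C6, from the alkene face of the C12 methylene and anti to the pseudoaxial C26 branch and the boron-bound C10 oxygen, which sets C6.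

Step 9
Reactants: 16 C7 alcohol
Product: 17 C7 ketone
Conditions: Dess–Martin periodinane, NaHCO3, CH2Cl2, rt
Reagents that add atoms: none
Why: Dess–Martin oxidation of the secondary alcohol under buffered, non-basic conditions leaves the tertiary alcohol alone and does not epimerise C6, now α to the ketone.

Step 10
Reactants: 17 C7 ketone
Product: 18 C7 isopropenyl carbinol (C7 configuration of no consequence)
Conditions: CH2=C(CH3)MgBr, CeCl3, THF, −78 °C
Reagents that add atoms: isopropenylmagnesium bromide CC(=C)[Mg]Br
Why: Organocerium 1,2-addition delivers the three carbons C1, C2 and the C2 methyl to the hindered, enolisable ketone without touching the lactone.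

Step 11
Reactants: 18 isopropenyl carbinol; 2 N,N-dimethylmethyleneiminium iodide
Product: 21 α-methylene lactone (C15=C27), via lactone Mannich base 19 (not isolated), via ammonium iodide 20 (not isolated)
Conditions: LiN(iPr)2 (3.5 equiv), THF, −78 °C; 2, −78 to 0 °C; then MeI, MeOH, rt; then aq. NaHCO3, CH2Cl2, rt
Reagents that add atoms: none
Why: α-Methylenation of the γ-lactone by Mannich reaction of its lithium enolate, N-quaternisation and E1cB elimination of trimethylamine under mild base, which avoids exo-to-endo isomerisation.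

Step 12
Reactants: 21 α-methylene lactone
Product: 22 (2Z)-enal (C7=C2(CH3)CHO, CHO syn to C6)
Conditions: pyridinium chlorochromate (C5H5NH)[CrO3Cl], 4 Å molecular sieves, CH2Cl2, rt
Reagents that add atoms: pyridinium chlorochromate [O-][Cr](=O)(=O)Cl.c1cc[nH+]cc1
Why: Babler–Dauben oxidative transposition: the chromate ester of the tertiary allylic alcohol undergoes a [3,3] shift and oxidation, and the chair-like shift should put the bulkier CH3 on the C8 side and the oxygenated carbon syn to the substituted C6.

Step 13
Reactants: 22 enal lactone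
Product: 23 lactol allylic alcohol (C16 lactol, anomers; C1 = CH2OH)
Conditions: iBu2AlH (5 equiv), CH2Cl2, −78 °C; potassium sodium tartrate work-up
Reagents that add atoms: none
Why: Hydride reduction stops at the lactol (aluminium hemiacetal stable at −78 °C) and reduces the enal 1,2 to the allylic alcohol, which masks the aldehyde for the next two steps with retention of alkene geometry.

Step 14
Reactants: 23 lactol allylic alcohol
Product: 24 (E)-dienyl pinacol boronate triol (C15(=CH2)–C16H=C17H–Bpin; free 26-OH, 10-OH, 1-OH)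
Conditions: CH2(Bpin)2, lithium 2,2,6,6-tetramethylpiperidide, THF, 0 °C; then 23, −78 °C to rt
Reagents that add atoms: bis(pinacolato)borylmethane CC1(C)OB(CB2OC(C)(C)C(C)(C)O2)OC1(C)C
Why: Boron–Wittig olefination of the hydroxy-aldehyde form of the lactol gives the E alkenyl boronate by syn-elimination and frees the C26 hydroxyl.

Step 15
Reactants: 25 prop-2-yn-1-ol; 26 5-bromo-2-methylpent-2-ene
Product: 28 (Z)-3-iodo-2-(4-methylpent-3-en-1-yl)prop-2-en-1-ol, via homoprenylmagnesium bromide 27 (not isolated)
Conditions: 26, Mg, THF; then 25, CuI (10 mol%), Et2O–THF, −10 °C to rt; then I2, −78 to 0 °C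
Reagents that add atoms: iodine II
Why: Copper-catalysed anti-carbomagnesiation of the propargylic alkoxide puts the alkyl group on the internal carbon and magnesium, chelated by oxygen, cis to CH2O, and iodinolysis retains this geometry.

Step 16
Reactants: 28 (Z)-iodo allylic alcohol
Product: 29 its tert-butyldimethylsilyl ether
Conditions: TBSCl, imidazole, DMF, rt
Reagents that add atoms: tert-butyldimethylsilyl chloride CC(C)(C)[Si](C)(C)Cl
Why: Silylation of the primary allylic alcohol so that it survives the later allylic oxidation.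

Step 17
Reactants: 24 dienyl boronate; 29 (Z)-alkenyl iodide
Product: 30 bis-silyl triene triol (16E,18Z)
Conditions: Pd(PPh3)4 (5 mol%), aq. K3PO4, THF, 40 °C
Reagents that add atoms: none
Why: Suzuki–Miyaura coupling of alkenyl boronate and alkenyl iodide proceeds with retention at both partners and tolerates the free alcohols.

Step 18
Reactants: 30 triene triol
Product: 31 bis-silyl enal
Conditions: activated MnO2 (excess), CH2Cl2, rt
Reagents that add atoms: none
Why: MnO2 oxidises only the primary allylic alcohol at C1; the secondary homoallylic and tertiary alcohols, the silyl ethers and the alkene geometries are untouched.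

Step 19
Reactants: 31 bis-silyl enal
Product: 32 CNP0249558.2 (target)
Conditions: Bu4NF, AcOH, THF, 0 °C to rt
Reagents that add atoms: none
Why: Fluoride-mediated cleavage of both primary silyl ethers, buffered with acetic acid to protect the enal and the γ-stereocentre C6 from base.

Compound list
1 | cyclohexane-1,3-dione | O=C1CCCC(=O)C1 | starting material
2 | N,N-dimethylmethyleneiminium iodide | C[N+](C)=C.[I-] | starting material
3 | 2-[(dimethylamino)methyl]-3-hydroxycyclohex-2-en-1-one | CN(C)CC1=C(O)CCCC1=O | intermediate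
4 | (5R)-5-[(1R,2S,5R)-menthyloxy]furan-2(5H)-one | O=C1C=C[C@H](O[C@@H]2C[C@H](C)CC[C@H]2C(C)C)O1 | starting material
5 | nitromethane | C[N+](=O)[O-] | starting material
6 | (4S,5R)-5-[(1R,2S,5R)-menthyloxy]-4-(nitromethyl)dihydrofuran-2(3H)-one | O=C1C[C@@H](C[N+](=O)[O-])[C@H](O[C@@H]2C[C@H](C)CC[C@H]2C(C)C)O1 | intermediate
7 | 2-methylenecyclohexane-1,3-dione | C=C1C(=O)CCCC1=O | intermediate
8 | nitro Michael adduct, 2-[2-nitro-2-(menthyloxy lactone)ethyl]cyclohexane-1,3-dione | O=C1C[C@@H](C(CC2C(=O)CCCC2=O)[N+](=O)[O-])[C@H](O[C@@H]3C[C@H](C)CC[C@H]3C(C)C)O1 | intermediate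
9 | nitro spiro lactone dione (C13 epimers; C14, C26 as in target) | O=C1C[C@H]2C([N+](=O)[O-])CC3(C(=O)CCCC3=O)[C@H]2O1 | intermediate
10 | spiro lactone dione | O=C1C[C@H]2CCC3(C(=O)CCCC3=O)[C@H]2O1 | intermediate
11 | mono enol triflate (C6 OTf, C10 ketone) | O=C1C[C@H]2CC[C@@]3(C(=O)CCC=C3OS(=O)(=O)C(F)(F)F)[C@H]2O1 | intermediate
12 | C10 tertiary alcohol enol triflate | O=C1C[C@H]2CC[C@@]3([C@@](C)(O)CCC=C3OS(=O)(=O)C(F)(F)F)[C@H]2O1 | intermediate
13 | allyloxy(tert-butyl)dimethylsilane | C=CCO[Si](C)(C)C(C)(C)C | starting material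
14 | B-[3-(tert-butyldimethylsilyloxy)propyl]-9-borabicyclo[3.3.1]nonane | CC(C)(C)[Si](C)(C)OCCCB1C2CCCC1CCC2 | intermediate
15 | C6-(3-silyloxypropyl) cyclohexene | O=C1C[C@H]2CC[C@@]3([C@@](C)(O)CCC=C3CCCO[Si](C)(C)C(C)(C)C)[C@H]2O1 | intermediate
16 | C7 alcohol | O=C1C[C@H]2CC[C@@]3([C@@](C)(O)CC[C@H](O)[C@H]3CCCO[Si](C)(C)C(C)(C)C)[C@H]2O1 | intermediate
17 | C7 ketone | O=C1C[C@H]2CC[C@@]3([C@@](C)(O)CCC(=O)[C@H]3CCCO[Si](C)(C)C(C)(C)C)[C@H]2O1 | intermediate
18 | C7 isopropenyl carbinol | O=C1C[C@H]2CC[C@@]3([C@@](C)(O)CCC(O)(C(C)=C)[C@H]3CCCO[Si](C)(C)C(C)(C)C)[C@H]2O1 | intermediate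
19 | α-(dimethylaminomethyl) lactone | O=C1C(CN(C)C)[C@H]2CC[C@@]3([C@@](C)(O)CCC(O)(C(C)=C)[C@H]3CCCO[Si](C)(C)C(C)(C)C)[C@H]2O1 | intermediate
20 | α-(trimethylammoniomethyl) lactone iodide | O=C1C(C[N+](C)(C)C)[C@H]2CC[C@@]3([C@@](C)(O)CCC(O)(C(C)=C)[C@H]3CCCO[Si](C)(C)C(C)(C)C)[C@H]2O1.[I-] | intermediate
21 | α-methylene lactone | O=C1C(=C)[C@H]2CC[C@@]3([C@@](C)(O)CCC(O)(C(C)=C)[C@H]3CCCO[Si](C)(C)C(C)(C)C)[C@H]2O1 | intermediate
22 | (2Z)-enal α-methylene lactone | O=C1C(=C)[C@H]2CC[C@@]3([C@@](C)(O)CC/C(=C(\C)C=O)[C@H]3CCCO[Si](C)(C)C(C)(C)C)[C@H]2O1 | intermediate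
23 | lactol allylic alcohol | OC1C(=C)[C@H]2CC[C@@]3([C@@](C)(O)CC/C(=C(\C)CO)[C@H]3CCCO[Si](C)(C)C(C)(C)C)[C@H]2O1 | intermediate
24 | (E)-dienyl pinacol boronate triol | C=C(/C=C/B1OC(C)(C)C(C)(C)O1)[C@H]1CC[C@]2([C@H](CCCO[Si](C)(C)C(C)(C)C)/C(=C(/C)CO)CC[C@]2(C)O)[C@H]1O | intermediate
25 | prop-2-yn-1-ol | C#CCO | starting material
26 | 5-bromo-2-methylpent-2-ene | CC(C)=CCCBr | starting material
27 | (4-methylpent-3-en-1-yl)magnesium bromide | CC(C)=CCC[Mg]Br | intermediate
28 | (Z)-3-iodo-2-(4-methylpent-3-en-1-yl)prop-2-en-1-ol | I/C=C(\CO)CCC=C(C)C | intermediate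
29 | (Z)-tert-butyl{[3-iodo-2-(4-methylpent-3-en-1-yl)prop-2-en-1-yl]oxy}dimethylsilane | I/C=C(\CO[Si](C)(C)C(C)(C)C)CCC=C(C)C | intermediate
30 | bis-silyl triene triol (all stereocentres as in target) | C=C(/C=C/C=C(\CO[Si](C)(C)C(C)(C)C)CCC=C(C)C)[C@H]1CC[C@]2([C@H](CCCO[Si](C)(C)C(C)(C)C)/C(=C(/C)CO)CC[C@]2(C)O)[C@H]1O | intermediate
31 | bis-silyl enal | C=C(/C=C/C=C(\CO[Si](C)(C)C(C)(C)C)CCC=C(C)C)[C@H]1CC[C@]2([C@H](CCCO[Si](C)(C)C(C)(C)C)/C(=C(/C)C=O)CC[C@]2(C)O)[C@H]1O | intermediate
32 | CNP0249558.2 | C=C(/C=C/C=C(\CO)CCC=C(C)C)[C@H]1CC[C@]2([C@H](CCCO)/C(=C(/C)C=O)CC[C@]2(C)O)[C@H]1O | target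

Total step count: 19. Longest linear sequence: 16 steps (steps 2–14 and 17–19, from 4 to 32).

Steps most likely to fail

Step 5: the enolisation may not distinguish the two diastereotopic carbonyl groups well enough, which would erode the configuration at C11. The fallback replaces kinetic by thermodynamic differentiation and sets out from 10. Reversible mono-ketalisation (ethylene glycol, TsOH, benzene, water separator) should place the dioxolane on the carbonyl remote from the lactone and give the mono-ketal F6. MeLi/CeCl3 then gives the tertiary alcohol F7, and aqueous HCl in THF the β-hydroxy ketone F8. Double deprotonation with KN(SiMe3)2 (2.2 equiv) followed by PhNTf2 comes back to the route at 12.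

Step 4: the secondary nitro group may resist radical C–N cleavage, through slow fragmentation or competing reduction at nitrogen. The fallback removes the group ionically through a carbonyl and sets out from 9. A reductive Nef reaction (Et3N; TiCl3, NH4OAc, aqueous THF) gives the cyclopentanone F4. TsNHNH2 converts its unhindered ketone into the tosylhydrazone F5, and reduction with catecholborane followed by NaOAc comes back to the route at 10.

Step 3: the nitronate may be alkylated twice, the nitro group may be lost by Nef-type hydrolysis on acidification, or the acetal may ionise too slowly. The fallback uses a radical instead of a nitronate Michael addition and sets out from 4. Benzophenone-sensitised photoaddition of methanol gives the trans hydroxymethyl lactone F1, and an Appel reaction (I2, PPh3, imidazole) the iodide F2. Giese addition of its primary radical (Bu3SnH, AIBN, benzene, 80 °C) to 7 released from 3 gives the 2-alkyl dione F3. TFA–H2O closes F3 by the same aldol-lactonisation and comes back to the route at 10, so that step 4 is not needed.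

Further compounds
F1 | step 3 | (4S,5R)-4-(hydroxymethyl)-5-[(1R,2S,5R)-menthyloxy]dihydrofuran-2(3H)-one | O=C1C[C@@H](CO)[C@H](O[C@@H]2C[C@H](C)CC[C@H]2C(C)C)O1
F2 | step 3 | (4R,5R)-4-(iodomethyl)-5-[(1R,2S,5R)-menthyloxy]dihydrofuran-2(3H)-one | O=C1C[C@@H](CI)[C@H](O[C@@H]2C[C@H](C)CC[C@H]2C(C)C)O1
F3 | step 3 | 2-[2-(menthyloxy lactone)ethyl]cyclohexane-1,3-dione | O=C1C[C@@H](CCC2C(=O)CCCC2=O)[C@H](O[C@@H]3C[C@H](C)CC[C@H]3C(C)C)O1
F4 | step 4 | spiro lactone trione (C13 ketone) | O=C1C[C@H]2C(=O)CC3(C(=O)CCCC3=O)[C@H]2O1
F5 | step 4 | C13 tosylhydrazone of F4 | O=C1C[C@H]2C(=NNS(=O)(=O)c3ccc(C)cc3)CC4(C(=O)CCCC4=O)[C@H]2O1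
F6 | step 5 | mono-dioxolane of 10 (ketal on C6, ketone C10) | O=C1C[C@H]2CC[C@@]3(C(=O)CCCC34OCCO4)[C@H]2O1
F7 | step 5 | C10 tertiary alcohol ketal | O=C1C[C@H]2CC[C@@]3([C@@](C)(O)CCCC34OCCO4)[C@H]2O1
F8 | step 5 | C10 tertiary alcohol C6 ketone | O=C1C[C@H]2CC[C@@]3([C@@](C)(O)CCCC3=O)[C@H]2O1
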